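A direct plan would prepare each benzene ring separately in protected form: ring B as the aryl methyl carbonate A1 (six steps of protection, Dakin oxidation, ortho-formylation, reduction, silylation and acylation from 2-hydroxy-4-methoxybenzaldehyde) and ring A as the silylaryl triflate A2 (four steps from orcinol).
It would then join them by a fluoride-triggered aryne insertion into the ArO–CO2Me bond to give the protected diaryl ether A3, deprotect to the triol A4 and acetylate the benzylic alcohol.
Its weakest steps would be: (i) the aryne insertion into the carbonate, a reaction without precedent that would have to form the hindered C–O bond and the C–C bond together from two fully elaborated fragments, where plain aryloxide–aryne addition with protonation would consume both;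
(ii) the six-step chain to A1 (and the statistical mono-etherification of orcinol on the way to A2), which would only shuffle oxygen functions and protecting groups on a ready-made ring, many steps for little complexity;
(iii) the last-step acetylation of one primary alcohol beside two free phenols in A4, a chemoselectivity problem placed on the most precious material.

**Plan of the new route**

- Enabling feature: ring A carries CO2Me on C1 next to its ether carbon C6, and ring B carries a free OH on C2' next to its ether carbon C1'. This is the pattern left when a spiro[benzofuran-3-one-2,1'-cyclohexa-3',5'-dien-2'-one] is opened by methanol. The CH2O on C6' next to C1' is the CH2O of a phthalide.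
- Retrosynthesis: the ring A O–C1' ether bond and the ester C–OMe bond are cut and the ester carbon is re-joined to C1', giving a 2,2',6-trihydroxybenzophenone. Its ketone–ring A bond is then cut to an aryllithium from orcinol and a phthalide, whose lactone carbon ends as the CO2Me carbon and whose CH2O ends as CH2OAc.
- Order of rings: both benzene rings are bought and first joined through carbon. A spiro benzofuranone ring arises and is opened again in the last step, and only there does the diaryl ether exist.
- The weak steps no longer occur: the hindered C–O bond forms intramolecularly from a C–C bond made by an ordinary organolithium addition (no aryne, no intermolecular coupling of elaborated fragments). Ring B's oxygen pattern is bought with the phthalide, ring A stays symmetrical to the end, and the acetate goes onto the only hydroxyl present before any phenol is free.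

Key step: step 7

Remark: orcinol and 5,7-dimethoxyphthalide are taken as catalogue compounds.

**Route**

Step 1
Reactants: 1 orcinol (5-methylbenzene-1,3-diol)
Product: 2 1,3-bis(methoxymethoxy)-5-methylbenzene
Conditions: NaH, MOMCl, DMF, 0 °C to rt
Reagents that add atoms: chloromethyl methyl ether (MOMCl), COCCl
Why: Twofold Williamson O-alkylation (MOM protection) of the symmetrical diol runs to completion without any selectivity issue and installs the two acetal ethers that later direct lithiation to the carbon between them.

Step 2
Reactants: 3 5,7-dimethoxy-2-benzofuran-1(3H)-one (5,7-dimethoxyphthalide)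
Product: 4 7-hydroxy-5-methoxy-2-benzofuran-1(3H)-one
Conditions: BCl3 (1.1 equiv), CH2Cl2, −78 to 0 °C; then H2O
Reagents that add atoms: none
Why: Chelation-controlled Lewis-acid ether cleavage, in which BCl3 bridges the lactone carbonyl and the peri 7-methoxy oxygen and chloride removes only that methyl group, while the unassisted 5-methoxy group should stay intact at this temperature.

Step 3
Reactants: 4 7-hydroxy-5-methoxy-2-benzofuran-1(3H)-one
Product: 5 5-methoxy-7-(methoxymethoxy)-2-benzofuran-1(3H)-one
Conditions: NaH, MOMCl, DMF, 0 °C to rt
Reagents that add atoms: chloromethyl methyl ether (MOMCl), COCCl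
Why: O-alkylation of the sodium phenoxide (MOM protection) masks the acidic phenol before the organolithium step with a group that leaves under the same conditions as the ring A acetals.

Step 4
Reactants: 2 1,3-bis(methoxymethoxy)-5-methylbenzene; 5 5-methoxy-7-(methoxymethoxy)-2-benzofuran-1(3H)-one
Product: 7 [2,6-bis(methoxymethoxy)-4-methylphenyl][2-(hydroxymethyl)-4-methoxy-6-(methoxymethoxy)phenyl]methanone, via aryllithium 6 (not isolated)
Conditions: n-BuLi (1.15 equiv), THF, 0 °C; then 5, −78 to 0 °C; then H2O
Reagents that add atoms: none
Why: Directed ortho-metalation between the two OCH2OMe groups followed by acyl substitution at the lactone carbonyl opens the phthalide, so that its C1 becomes the diaryl ketone carbon and its CH2O is released as the primary alcohol, and the doubly ortho-substituted ketone should not add a second hindered aryllithium.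

Step 5
Reactants: 7 [2,6-bis(methoxymethoxy)-4-methylphenyl][2-(hydroxymethyl)-4-methoxy-6-(methoxymethoxy)phenyl]methanone
Product: 8 {2-[2,6-bis(methoxymethoxy)-4-methylbenzoyl]-5-methoxy-3-(methoxymethoxy)phenyl}methyl acetate
Conditions: Ac2O, pyridine, DMAP (cat.), CH2Cl2, 0 °C to rt
Reagents that add atoms: acetic anhydride, CC(=O)OC(C)=O
Why: DMAP-catalysed O-acylation of the only hydroxyl group present; any cyclic hemiketal form of 7 should be drained through the open hydroxy ketone, and the acetate then blocks ring–chain tautomerism.

Step 6
Reactants: 8 {2-[2,6-bis(methoxymethoxy)-4-methylbenzoyl]-5-methoxy-3-(methoxymethoxy)phenyl}methyl acetate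
Product: 9 [2-(2,6-dihydroxy-4-methylbenzoyl)-3-hydroxy-5-methoxyphenyl]methyl acetate
Conditions: ZnBr2, n-PrSH, CH2Cl2, 0 °C to rt
Reagents that add atoms: none
Why: Lewis-acid-assisted acetal cleavage with thiol capture of the methoxymethyl cation (so that it cannot alkylate the freed resorcinol ring) should remove all three aryl MOM ethers and leave the primary acetate, which sits meta to both ring B oxygens and is not prone to ionisation.

Step 7
Reactants: 9 [2-(2,6-dihydroxy-4-methylbenzoyl)-3-hydroxy-5-methoxyphenyl]methyl acetate
Product: 11 Betaethrin A, via spirodienone 10 (not isolated)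
Conditions: PhI(OAc)2 (1.0 equiv), (CF3)2CHOH, 0.01 M, −20 to 0 °C; then MeOH, Et3N, 0 °C to rt
Reagents that add atoms: methanol, CO
Why: PhI(OAc)2 oxidises the phenol of ring B, the hydroxyl of ring A that is not hydrogen-bonded to the ketone adds to the ipso carbon C1' of the resulting phenoxonium-type intermediate, and loss of iodobenzene gives the spiro cyclohexa-2,4-dienone 10; methanol with Et3N then adds to the benzofuranone carbonyl, and the bond from that carbon to the spiro carbon breaks in a retro-Claisen fragmentation whose leaving group is the phenoxide of re-aromatised ring B, so that the former ketone carbon becomes the CO2Me of ring A, the spiro carbon the ether carbon C1' and the dienone oxygen the free 2'-OH. The closest known reaction types are the oxidative phenol coupling of 2,2'-dihydroxybenzophenones to grisadienediones (the griseofulvin and geodin pattern) and the solvolytic cleavage of such spirodienones to diaryl ether esters (the asterric acid pattern). The one ring that is closed, the five-membered benzofuranone ring, forms by 5-exo attack of oxygen on C1' and is opened again in the same flask; the spiro carbon is the only new stereocentre, is formed racemic and is erased on ring opening. The step needs ring B, not ring A, to be dearomatised: ring A is a 2,6-dihydroxyaryl ketone held coplanar with the carbonyl by a hydrogen bond (an electron-poor vinylogous acid), whereas ring B, pushed out of conjugation by its CH2OAc group, keeps an electron-rich phenol whose C1' (ortho to OH, para to OMe) faces the second, in-plane hydroxyl of ring A; ring A is symmetrical, so either of its hydroxyls gives the same product. It also needs methanol to cleave at the benzofuranone carbonyl and spare the acetate: only cleavage there re-aromatises ring B, the dienone carbonyl is a deactivated vinylogous ester, and a primary acetate should not be transesterified by Et3N in methanol at this temperature.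

**Compound list**

1 | orcinol (5-methylbenzene-1,3-diol) | Cc1cc(O)cc(O)c1 | starting material
2 | 1,3-bis(methoxymethoxy)-5-methylbenzene | COCOc1cc(C)cc(OCOC)c1 | intermediate
3 | 5,7-dimethoxy-2-benzofuran-1(3H)-one (5,7-dimethoxyphthalide) | O=C1OCc2cc(OC)cc(OC)c12 | starting material
4 | 7-hydroxy-5-methoxy-2-benzofuran-1(3H)-one | O=C1OCc2cc(OC)cc(O)c12 | intermediate
5 | 5-methoxy-7-(methoxymethoxy)-2-benzofuran-1(3H)-one | O=C1OCc2cc(OC)cc(OCOC)c12 | intermediate
6 | [2,6-bis(methoxymethoxy)-4-methylphenyl]lithium | [Li]c1c(OCOC)cc(C)cc1OCOC | intermediate (not isolated)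
7 | [2,6-bis(methoxymethoxy)-4-methylphenyl][2-(hydroxymethyl)-4-methoxy-6-(methoxymethoxy)phenyl]methanone | COCOc1cc(C)cc(OCOC)c1C(=O)c1c(CO)cc(OC)cc1OCOC | intermediate
8 | {2-[2,6-bis(methoxymethoxy)-4-methylbenzoyl]-5-methoxy-3-(methoxymethoxy)phenyl}methyl acetate | COCOc1cc(C)cc(OCOC)c1C(=O)c1c(COC(C)=O)cc(OC)cc1OCOC | intermediate
9 | [2-(2,6-dihydroxy-4-methylbenzoyl)-3-hydroxy-5-methoxyphenyl]methyl acetate | CC(=O)OCc1cc(OC)cc(O)c1C(=O)c1c(O)cc(C)cc1O | intermediate
10 | (4-hydroxy-4'-methoxy-6-methyl-2',3-dioxo-3H-spiro[1-benzofuran-2,1'-cyclohexa[3,5]dien]-6'-yl)methyl acetate (racemic spirodienone) | CC(=O)OCC1=CC(OC)=CC(=O)C12Oc1cc(C)cc(O)c1C2=O | intermediate (not isolated)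
11 | Betaethrin A (methyl 2-[2-(acetoxymethyl)-6-hydroxy-4-methoxyphenoxy]-6-hydroxy-4-methylbenzoate; achiral) | COC(=O)c1c(O)cc(C)cc1Oc1c(O)cc(OC)cc1COC(C)=O | target

**Totals**

Total step count: 7. Longest linear sequence: 6 steps (3 → 4 → 5 → 7 → 8 → 9 → 11).

**Steps most likely to fail**

Step 7. What may go wrong: dearomatisation of the resorcinol-type ring A in place of ring B (attack of the ring B hydroxyl on the ring A ipso carbon, which would end in the isomeric ether), intermolecular phenol coupling, or capture of the oxidised phenol by the medium before the spiro ring closes. Fallback (sets out from 6 and 5, returns at 11): the diaryl ether would be closed by a copper-catalysed Ullmann coupling instead of an oxidation.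
- Quenching 6 with ClCO2Me would give methyl 2,6-bis(methoxymethoxy)-4-methylbenzoate F1, and ZnBr2/n-PrSH would free methyl 2,6-dihydroxy-4-methylbenzoate F2.
- Saponification of 5 (NaOH, aqueous THF) and acetylation of the sodium salt (Ac2O, pyridine) would give 2-(acetoxymethyl)-4-methoxy-6-(methoxymethoxy)benzoic acid F3.
- Ipso-bromodecarboxylation of this electron-rich acid (n-Bu4NBr3, K3PO4, MeCN) would give [2-bromo-5-methoxy-3-(methoxymethoxy)phenyl]methyl acetate F4.
- Coupling of F4 with an excess of F2 (CuI, picolinic acid, K3PO4, DMSO, 80 °C) would give methyl 2-[2-(acetoxymethyl)-4-methoxy-6-(methoxymethoxy)phenoxy]-6-hydroxy-4-methylbenzoate F5.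
- ZnBr2/n-PrSH would remove the last acetal ether to give 11.

Step 4. What may go wrong: deprotonation of the lactone CH2 group, or no addition at all, because the carbonyl of 5 is flanked by the peri acetal ether and the nucleophile carries two ortho substituents. Fallback (sets out from 5, returns at 8): the electrophile would be changed from the lactone to an aldehyde.
- i-Bu2AlH (toluene, −78 °C) would reduce 5 to the lactol 5-methoxy-7-(methoxymethoxy)-1,3-dihydro-2-benzofuran-1-ol F6.
- Two equivalents of 6 would first open F6 to the alkoxy aldehyde (regenerating 2) and then add, giving the diol [2,6-bis(methoxymethoxy)-4-methylphenyl][2-(hydroxymethyl)-4-methoxy-6-(methoxymethoxy)phenyl]methanol F7.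
- Ac2O/pyridine would acetylate only the primary alcohol, the diarylmethanol being shielded by four ortho substituents, to give (2-{[2,6-bis(methoxymethoxy)-4-methylphenyl](hydroxy)methyl}-5-methoxy-3-(methoxymethoxy)phenyl)methyl acetate F8.
- MnO2 (CH2Cl2) would oxidise the benzylic alcohol to ketone 8.

Step 6. What may go wrong: alkylation of the freed, highly nucleophilic resorcinol ring by the methoxymethyl cation, or Lewis-acid-assisted loss or thiol displacement of the benzylic acetate. Fallback (sets out from 7, returns at 9): the order would be inverted and the acylation made enzymatic.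
- HCl in MeOH at 0 °C would remove the acetal ethers before any acetate exists (methanol traps the cation as dimethoxymethane), giving (2,6-dihydroxy-4-methylphenyl)[2-hydroxy-6-(hydroxymethyl)-4-methoxyphenyl]methanone F9.
- Lipase-catalysed transesterification (immobilised Candida antarctica lipase B, vinyl acetate, MTBE, 35 °C), which does not acylate phenols, would acetylate the primary alcohol alone to give 9.

**Further compounds**

F1 | step 7 | methyl 2,6-bis(methoxymethoxy)-4-methylbenzoate | COCOc1cc(C)cc(OCOC)c1C(=O)OC
F2 | step 7 | methyl 2,6-dihydroxy-4-methylbenzoate | COC(=O)c1c(O)cc(C)cc1O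
F3 | step 7 | 2-(acetoxymethyl)-4-methoxy-6-(methoxymethoxy)benzoic acid | COCOc1cc(OC)cc(COC(C)=O)c1C(=O)O
F4 | step 7 | [2-bromo-5-methoxy-3-(methoxymethoxy)phenyl]methyl acetate | COCOc1cc(OC)cc(COC(C)=O)c1Br
F5 | step 7 | methyl 2-[2-(acetoxymethyl)-4-methoxy-6-(methoxymethoxy)phenoxy]-6-hydroxy-4-methylbenzoate | COCOc1cc(OC)cc(COC(C)=O)c1Oc1cc(C)cc(O)c1C(=O)OC
F6 | step 4 | 5-methoxy-7-(methoxymethoxy)-1,3-dihydro-2-benzofuran-1-ol (racemic) | COCOc1cc(OC)cc2c1C(O)OC2
F7 | step 4 | [2,6-bis(methoxymethoxy)-4-methylphenyl][2-(hydroxymethyl)-4-methoxy-6-(methoxymethoxy)phenyl]methanol (racemic) | COCOc1cc(C)cc(OCOC)c1C(O)c1c(CO)cc(OC)cc1OCOC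
F8 | step 4 | (2-{[2,6-bis(methoxymethoxy)-4-methylphenyl](hydroxy)methyl}-5-methoxy-3-(methoxymethoxy)phenyl)methyl acetate (racemic) | COCOc1cc(C)cc(OCOC)c1C(O)c1c(COC(C)=O)cc(OC)cc1OCOC
F9 | step 6 | (2,6-dihydroxy-4-methylphenyl)[2-hydroxy-6-(hydroxymethyl)-4-methoxyphenyl]methanone | Cc1cc(O)c(C(=O)c2c(O)cc(OC)cc2CO)c(O)c1
A1 | direct plan | 2-({[tert-butyl(dimethyl)silyl]oxy}methyl)-4-methoxy-6-(methoxymethoxy)phenyl methyl carbonate | COCOc1cc(OC)cc(CO[Si](C)(C)C(C)(C)C)c1OC(=O)OC
A2 | direct plan | 3-(methoxymethoxy)-5-methyl-2-(trimethylsilyl)phenyl trifluoromethanesulfonate | COCOc1cc(C)cc(OS(=O)(=O)C(F)(F)F)c1[Si](C)(C)C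
A3 | direct plan | methyl 2-[2-({[tert-butyl(dimethyl)silyl]oxy}methyl)-4-methoxy-6-(methoxymethoxy)phenoxy]-6-(methoxymethoxy)-4-methylbenzoate | COC(=O)c1c(OCOC)cc(C)cc1Oc1c(OCOC)cc(OC)cc1CO[Si](C)(C)C(C)(C)C
A4 | direct plan | methyl 2-hydroxy-6-[2-hydroxy-6-(hydroxymethyl)-4-methoxyphenoxy]-4-methylbenzoate | COC(=O)c1c(O)cc(C)cc1Oc1c(O)cc(OC)cc1CO
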